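## Retrosynthetic overview

1. **Key bond, made last: C5–C6.** The acid chain is numbered from the ester carbonyl C1, and C6 carries the pyrone. A thioester carbonyl is turned by Ni/Mn into an acyl-nickel acyl-anion equivalent. It is joined to racemic 2-(1-chloroethyl)pyrone, an α-cation (enolonium-type) equivalent of a carbon that is naturally nucleophilic. Two electrophilic carbons are thus coupled, and the ligand sets the labile C6 centre.
2. **Ester C–O bond.** A Yamaguchi esterification joins a C1-acid/C5-thioester building block to the mono-ketal form of the diketo alcohol (nonane numbering C3'–C7').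
3. **Acid part.** Double Fráter–Seebach methylation of dimethyl 3-hydroxyglutarate gives the meso anti,anti triad. This is closed to the all-cis cyclic anhydride. A catalytic desymmetrising thiolysis then fixes C2–C4 absolutely and differentiates the two ends.
4. **Alcohol part.** A proline aldol with dynamic kinetic resolution on thiopyran templates sets C4' and C6', followed by Raney Ni desulfurisation.
5. **Rings.** The γ-pyrone is the only ring of the target. It is formed first, from pentan-3-one and propanoic acid, and carried through. The thiopyran, dioxolane and anhydride rings are temporary.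

The sense of induction in the two catalyst-controlled steps (11 and 13) is not assigned in advance; both catalysts are sold in both (pseudo)enantiomeric forms, so the appropriate form of each can be used without changing the route.

## Route

Step 1
Reactants: 1 pentan-3-one; 2 propanoic acid
Product: 4 2,6-diethyl-3,5-dimethyl-4H-pyran-4-one, via 4,6-dimethylnonane-3,5,7-trione 3 (not isolated)
Conditions: 2 (2.5 equiv), polyphosphoric acid, 100 °C, 8 h; ice, aq NaHCO3
Reagents that add atoms: none
Why: Polyphosphoric-acid double C-acylation of the ketone at both α-carbons followed by cyclodehydration of the 1,3,5-trione is the classical γ-pyrone synthesis, and no stereocentre is formed.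

Step 2
Reactants: 4 2,6-diethyl-3,5-dimethyl-4H-pyran-4-one
Product: 6 (±)-2-(1-chloroethyl)-6-ethyl-3,5-dimethyl-4H-pyran-4-one, via lithium 2-ethylidenepyran-4-olate 5 (not isolated)
Conditions: LiN(SiMe3)2 (1.05 equiv), THF, −78 °C; cannulate into C2Cl6 (1.5 equiv), THF, −78 °C
Reagents that add atoms: hexachloroethane, ClC(Cl)(Cl)C(Cl)(Cl)Cl
Why: Lateral (vinylogous) deprotonation of one of the two equivalent ethyl groups and electrophilic chlorination at the exocyclic carbon restores the pyrone; the racemic centre is resolved later in the stereoconvergent step 13.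

Step 3
Reactants: 7 methyl 4-oxotetrahydro-2H-thiopyran-3-carboxylate
Product: 8 methyl (±)-1,4-dioxa-8-thiaspiro[4.5]decane-6-carboxylate
Conditions: HOCH2CH2OH (3 equiv), p-TsOH·H2O (5 mol %), toluene, Dean–Stark reflux
Reagents that add atoms: ethane-1,2-diol, OCCO
Why: Acid-catalysed ketalisation with azeotropic water removal masks the future C7' ketone so that the derived aldehyde is not a β-keto aldehyde.

Step 4
Reactants: 8 methyl (±)-1,4-dioxa-8-thiaspiro[4.5]decane-6-carboxylate
Product: 9 (±)-1,4-dioxa-8-thiaspiro[4.5]decane-6-carbaldehyde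
Conditions: iBu2AlH (1.1 equiv), CH2Cl2, −78 °C; MeOH, then aqueous tartrate work-up
Reagents that add atoms: none
Why: Partial ester reduction stops at the aldehyde because the tetrahedral aluminate, chelated by a ketal oxygen, survives at −78 °C until the quench.

Step 5
Reactants: 9 (±)-1,4-dioxa-8-thiaspiro[4.5]decane-6-carbaldehyde; 10 tetrahydro-4H-thiopyran-4-one
Product: 11 (3R)-3-{(S)-hydroxy[(6R)-1,4-dioxa-8-thiaspiro[4.5]decan-6-yl]methyl}tetrahydro-4H-thiopyran-4-one
Conditions: (R)-proline (0.5 equiv), 10 (3 equiv), wet DMSO, rt, 4 d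
Reagents that add atoms: none
Why: In this proline-catalysed enamine aldol with dynamic kinetic resolution, the hydrogen-bonded chair transition state gives the anti aldol with (R)-C4', and only the rapidly racemising aldehyde enantiomer that reacts in the Felkin sense is consumed, which sets (R)-C6'.

Step 6
Reactants: 11 (3R)-3-{(S)-hydroxy[(6R)-1,4-dioxa-8-thiaspiro[4.5]decan-6-yl]methyl}tetrahydro-4H-thiopyran-4-one
Product: 12 (4R,5S,6R)-6-(2-ethyl-1,3-dioxolan-2-yl)-5-hydroxy-4-methylheptan-3-one
Conditions: Raney Ni (W-2), NaH2PO2·H2O, AcOH/NaOAc buffer (pH 5.2), EtOH, rt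
Reagents that add atoms: none
Why: Raney nickel desulfurisation turns each CH2–S–CH2 unit into a methyl and an ethyl terminus, and the buffered hypophosphite medium spares the ketone, the ketal and the three stereocentres.

Step 7
Reactants: 13 dimethyl 3-hydroxypentanedioate
Product: 15 dimethyl (2R,3r,4S)-3-hydroxy-2,4-dimethylpentanedioate (meso), via anti-monomethyl diester 14 (not isolated)
Conditions: LiN(iPr)2 (2.2 equiv), THF, −78 → −20 °C; MeI (1.05 equiv); then LiN(iPr)2 (1.2 equiv), −78 → −20 °C; MeI (1.5 equiv); AcOH quench, −78 °C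
Reagents that add atoms: iodomethane, CI
Why: In this Fráter–Seebach alkylation run twice in one flask, the chelated lithium alkoxide–enolate is methylated anti to the C3 substituent, first on one arm and then on the less hindered other arm, giving the anti,anti relative configuration of C2–C4.

Step 8
Reactants: 15 dimethyl (2R,3r,4S)-3-hydroxy-2,4-dimethylpentanedioate
Product: 16 dimethyl (2R,3r,4S)-3-[(tert-butyldimethylsilyl)oxy]-2,4-dimethylpentanedioate
Conditions: TBSOTf (1.3 equiv), 2,6-lutidine (2 equiv), CH2Cl2, 0 °C → rt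
Reagents that add atoms: tert-butyldimethylsilyl trifluoromethanesulfonate, CC(C)(C)[Si](C)(C)OS(=O)(=O)C(F)(F)F
Why: Silyl triflate silylation protects the hindered carbinol under non-epimerising conditions so that it cannot lactonise or acylate later.

Step 9
Reactants: 16 dimethyl (2R,3r,4S)-3-[(tert-butyldimethylsilyl)oxy]-2,4-dimethylpentanedioate
Product: 17 (2R,3r,4S)-3-[(tert-butyldimethylsilyl)oxy]-2,4-dimethylpentanedioic acid
Conditions: LiOH·H2O (6 equiv), THF/MeOH/H2O (2:1:1), rt → 40 °C; 1 M HCl to pH 3, 0 °C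
Reagents that add atoms: lithium hydroxide, [Li+].[OH-]
Why: Saponification of the methyl esters is faster than α-deprotonation, and each carboxylate formed shuts down enolisation and β-elimination, as in the unmethylated 3-silyloxyglutarate series.

Step 10
Reactants: 17 (2R,3r,4S)-3-[(tert-butyldimethylsilyl)oxy]-2,4-dimethylpentanedioic acid
Product: 18 (3R,4r,5S)-4-[(tert-butyldimethylsilyl)oxy]-3,5-dimethyloxane-2,6-dione (meso all-cis anhydride)
Conditions: DCC (1.05 equiv), CH2Cl2, 0 °C → rt; filter
Reagents that add atoms: none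
Why: Carbodiimide cyclodehydration closes the six-membered anhydride at room temperature, which avoids the thermal epimerisation expected in hot acetic anhydride.

Step 11
Reactants: 18 (3R,4r,5S)-4-[(tert-butyldimethylsilyl)oxy]-3,5-dimethyloxane-2,6-dione
Product: 19 (2R,3S,4S)-3-[(tert-butyldimethylsilyl)oxy]-5-(ethylsulfanyl)-2,4-dimethyl-5-oxopentanoic acid
Conditions: EtSH (2 equiv), N-(6'-methoxycinchonan-9-yl)-3,5-bis(trifluoromethyl)benzenesulfonamide (10 mol %, 9-epi-quinidine or 9-epi-quinine form, chosen to give 19), MTBE, −20 °C → rt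
Reagents that add atoms: ethanethiol, CCS
Why: In this organocatalytic desymmetrising thiolysis, the bifunctional cinchona sulfonamide binds the anhydride and delivers the thiol to the carbonyl next to the (S)-α-carbon, which fixes the absolute configuration of C2, C3 and C4 and leaves C1 as free acid and C5 as acyl donor.

Step 12
Reactants: 19 (2R,3S,4S)-3-[(tert-butyldimethylsilyl)oxy]-5-(ethylsulfanyl)-2,4-dimethyl-5-oxopentanoic acid; 12 (4R,5S,6R)-6-(2-ethyl-1,3-dioxolan-2-yl)-5-hydroxy-4-methylheptan-3-one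
Product: 21 (2R,3S,4R)-2-(2-ethyl-1,3-dioxolan-2-yl)-4-methyl-5-oxoheptan-3-yl (2R,3S,4S)-3-[(tert-butyldimethylsilyl)oxy]-5-(ethylsulfanyl)-2,4-dimethyl-5-oxopentanoate, via mixed 2,4,6-trichlorobenzoic anhydride 20 (not isolated)
Conditions: 2,4,6-Cl3C6H2COCl (1.2 equiv), Et3N (1.5 equiv), toluene, rt; then 12 (1.2 equiv), DMAP (2 equiv), toluene, rt → 40 °C
Reagents that add atoms: none
Why: The Yamaguchi esterification acylates hindered secondary alcohols through the acylpyridinium ion, the S-ethyl thioester is inert to DMAP, and the most base-labile centre C6 does not yet exist.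

Step 13
Reactants: 21 (2R,3S,4R)-2-(2-ethyl-1,3-dioxolan-2-yl)-4-methyl-5-oxoheptan-3-yl (2R,3S,4S)-3-[(tert-butyldimethylsilyl)oxy]-5-(ethylsulfanyl)-2,4-dimethyl-5-oxopentanoate; 6 (±)-2-(1-chloroethyl)-6-ethyl-3,5-dimethyl-4H-pyran-4-one
Product: 22 (2R,3S,4R)-2-(2-ethyl-1,3-dioxolan-2-yl)-4-methyl-5-oxoheptan-3-yl (2R,3R,4S,6S)-3-[(tert-butyldimethylsilyl)oxy]-6-(6-ethyl-3,5-dimethyl-4-oxo-4H-pyran-2-yl)-2,4-dimethyl-5-oxoheptanoate
Conditions: NiCl2(dme) (15 mol %), Ph-BOX [2,2'-(propane-2,2-diyl)bis(4-phenyl-4,5-dihydrooxazole)] (33 mol %, enantiomer chosen for the (S)-C6 configuration), Mn powder (3 equiv), 2,6-dimethylbenzoic acid (0.75 equiv), 3 Å MS, 6 (2 equiv), DMA/THF (3:7), 20 °C, 36 h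
Reagents that add atoms: none
Why: Proposed new method: zerovalent nickel inserts into the C(acyl)–S bond and Mn reduces the acyl-nickel thiolate to a monovalent acyl-nickel that acts as the C5 acyl-anion equivalent; this abstracts chlorine from either enantiomer of 6 to give a planar radical stabilised by the pyrone (a vinylogous α-carbonyl radical), which recombines at nickel, and reductive elimination from the trivalent acyl(alkyl)nickel forges C5–C6 with the bis(oxazoline) pocket selecting the face that gives (S)-C6; the medium is base-free, so neither C6 nor the β-acyloxy ketone is endangered; the closest known reaction types are the enantioconvergent nickel/bis(oxazoline) reductive acyl cross-coupling of acid chlorides with racemic secondary benzylic chlorides and the nickel-catalysed reductive ketone synthesis from thioesters, which also reaches ketones flanked by two branched carbons.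

Step 14
Reactants: 22 (2R,3S,4R)-2-(2-ethyl-1,3-dioxolan-2-yl)-4-methyl-5-oxoheptan-3-yl (2R,3R,4S,6S)-3-[(tert-butyldimethylsilyl)oxy]-6-(6-ethyl-3,5-dimethyl-4-oxo-4H-pyran-2-yl)-2,4-dimethyl-5-oxoheptanoate
Product: 23 (4R,6R)-4,6-dimethyl-3,7-dioxononan-5-yl (2R,3R,4S,6S)-6-(6-ethyl-3,5-dimethyl-4-oxo-4H-pyran-2-yl)-3-hydroxy-2,4-dimethyl-5-oxoheptanoate (target)
Conditions: 48% aq HF/MeCN (1:9), 0 °C → rt
Reagents that add atoms: water, O
Why: Acidic global deprotection (fluoride-assisted desilylation and ketal hydrolysis) avoids base, so no α-centre epimerises and no acyloxy group is eliminated; unmasking C7' makes the two (R)-arms identical, so the carbinol carbon C5' ceases to be stereogenic, as in the target.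

## Compound list

1 | pentan-3-one | CCC(=O)CC | starting material
2 | propanoic acid | CCC(=O)O | starting material
3 | 4,6-dimethylnonane-3,5,7-trione (stereoisomer and enol mixture) | CCC(=O)C(C)C(=O)C(C)C(=O)CC | intermediate (not isolated)
4 | 2,6-diethyl-3,5-dimethyl-4H-pyran-4-one | CCc1oc(CC)c(C)c(=O)c1C | intermediate
5 | lithium 6-ethyl-2-ethylidene-3,5-dimethyl-2H-pyran-4-olate | CC=C1OC(CC)=C(C)C([O-])=C1C.[Li+] | intermediate (not isolated)
6 | (±)-2-(1-chloroethyl)-6-ethyl-3,5-dimethyl-4H-pyran-4-one | CC(Cl)c1oc(CC)c(C)c(=O)c1C | intermediate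
7 | methyl 4-oxotetrahydro-2H-thiopyran-3-carboxylate (racemic) | COC(=O)C1CSCCC1=O | starting material
8 | methyl (±)-1,4-dioxa-8-thiaspiro[4.5]decane-6-carboxylate | COC(=O)C1CSCCC12OCCO2 | intermediate
9 | (±)-1,4-dioxa-8-thiaspiro[4.5]decane-6-carbaldehyde | O=CC1CSCCC12OCCO2 | intermediate
10 | tetrahydro-4H-thiopyran-4-one | O=C1CCSCC1 | starting material
11 | (3R)-3-{(S)-hydroxy[(6R)-1,4-dioxa-8-thiaspiro[4.5]decan-6-yl]methyl}tetrahydro-4H-thiopyran-4-one | O=C1CCSC[C@@H]1[C@H](O)[C@H]2CSCCC23OCCO3 | intermediate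
12 | (4R,5S,6R)-6-(2-ethyl-1,3-dioxolan-2-yl)-5-hydroxy-4-methylheptan-3-one | CCC(=O)[C@H](C)[C@H](O)[C@@H](C)C1(CC)OCCO1 | intermediate
13 | dimethyl 3-hydroxypentanedioate | COC(=O)CC(O)CC(=O)OC | starting material
14 | dimethyl (2RS,3RS)-3-hydroxy-2-methylpentanedioate (racemic anti isomer, one enantiomer drawn; lithium alkoxide in the flask) | COC(=O)[C@H](C)[C@H](O)CC(=O)OC | intermediate (not isolated)
15 | dimethyl (2R,3r,4S)-3-hydroxy-2,4-dimethylpentanedioate (meso, anti,anti) | COC(=O)[C@H](C)[C@H](O)[C@H](C)C(=O)OC | intermediate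
16 | dimethyl (2R,3r,4S)-3-[(tert-butyldimethylsilyl)oxy]-2,4-dimethylpentanedioate (meso) | COC(=O)[C@H](C)[C@H](O[Si](C)(C)C(C)(C)C)[C@H](C)C(=O)OC | intermediate
17 | (2R,3r,4S)-3-[(tert-butyldimethylsilyl)oxy]-2,4-dimethylpentanedioic acid (meso) | OC(=O)[C@H](C)[C@H](O[Si](C)(C)C(C)(C)C)[C@H](C)C(=O)O | intermediate
18 | (3R,4r,5S)-4-[(tert-butyldimethylsilyl)oxy]-3,5-dimethyloxane-2,6-dione (meso, all-cis) | O=C1[C@H](C)[C@H](O[Si](C)(C)C(C)(C)C)[C@H](C)C(=O)O1 | intermediate
19 | (2R,3S,4S)-3-[(tert-butyldimethylsilyl)oxy]-5-(ethylsulfanyl)-2,4-dimethyl-5-oxopentanoic acid | OC(=O)[C@H](C)[C@H](O[Si](C)(C)C(C)(C)C)[C@H](C)C(=O)SCC | intermediate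
20 | mixed anhydride of 19 with 2,4,6-trichlorobenzoic acid | O=C(OC(=O)[C@H](C)[C@H](O[Si](C)(C)C(C)(C)C)[C@H](C)C(=O)SCC)c1c(Cl)cc(Cl)cc1Cl | intermediate (not isolated)
21 | (2R,3S,4R)-2-(2-ethyl-1,3-dioxolan-2-yl)-4-methyl-5-oxoheptan-3-yl (2R,3S,4S)-3-[(tert-butyldimethylsilyl)oxy]-5-(ethylsulfanyl)-2,4-dimethyl-5-oxopentanoate | CCC(=O)[C@H](C)[C@H](OC(=O)[C@H](C)[C@H](O[Si](C)(C)C(C)(C)C)[C@H](C)C(=O)SCC)[C@@H](C)C1(CC)OCCO1 | intermediate
22 | (2R,3S,4R)-2-(2-ethyl-1,3-dioxolan-2-yl)-4-methyl-5-oxoheptan-3-yl (2R,3R,4S,6S)-3-[(tert-butyldimethylsilyl)oxy]-6-(6-ethyl-3,5-dimethyl-4-oxo-4H-pyran-2-yl)-2,4-dimethyl-5-oxoheptanoate | CCC(=O)[C@H](C)[C@H](OC(=O)[C@H](C)[C@H](O[Si](C)(C)C(C)(C)C)[C@H](C)C(=O)[C@@H](C)c1oc(CC)c(C)c(=O)c1C)[C@@H](C)C2(CC)OCCO2 | intermediate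
23 | (4R,6R)-4,6-dimethyl-3,7-dioxononan-5-yl (2R,3R,4S,6S)-6-(6-ethyl-3,5-dimethyl-4-oxo-4H-pyran-2-yl)-3-hydroxy-2,4-dimethyl-5-oxoheptanoate | CCC(=O)[C@H](C)C(OC(=O)[C@H](C)[C@H](O)[C@H](C)C(=O)[C@@H](C)c1oc(CC)c(C)c(=O)c1C)[C@@H](C)C(=O)CC | target

## Summary

Total step count: 14.

Longest linear sequence: 8 steps (steps 7–14, from 13). The alcohol branch (steps 3–6) and the pyrone branch (steps 1–2) run in parallel.

## Three steps most likely to fail

**Step 13 (key coupling).** The S-ethyl thioester of the large, α-branched acyl partner may enter the nickel cycle too slowly. The chiral acyl group may also override the ligand at C6.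

The fallback keeps the same C5–C6 bond, but makes it earlier on a small and more reactive acyl donor, and reverses the order of ketone and ester formation. It sets out from 18 and comes back at 22.
- Thiolysis of 18 with the pseudo-enantiomer of the sulfonamide chosen in step 11 gives the enantiomeric hemithioester F1, whose free acid is now C5.
- 1-Chloro-N,N,2-trimethylprop-1-en-1-amine converts it under neutral conditions into the acid chloride F2.
- F2 is coupled with 6 under NiCl2(dme)/Ph-BOX/Mn, where the acid chloride reacts far faster than the spectator thioester, to give the keto thioester F3.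
- AgOSO2CF3, buffered with 2,6-di-tert-butyl-4-methylpyridine, then activates sulfur and transfers the C1 acyl group to alcohol 12 without base, giving 22.

**Step 12 (esterification).** The carbinol of 12 is flanked by a neopentyl-like ketal arm and may resist acylation.

The fallback changes the protecting-group logic so that the alcohol is smaller. It sets out from 12 and comes back at 23.
- FeCl3·6H2O in CH2Cl2/acetone removes the ketal first and gives the diketo alcohol F4, whose carbinol carbon is no longer stereogenic.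
- F4 is acylated with 19 using 2-methyl-6-nitrobenzoic anhydride and DMAP to give the diketo ester thioester F5.
- The nickel coupling of step 13 with 6 gives the silyl-protected target F6.
- HF·pyridine in THF then gives 23.

**Step 11 (desymmetrising thiolysis).** The doubly α-branched anhydride may react slowly or with low selectivity with a thiol.

The fallback replaces catalytic thiolysis by stoichiometric alkaloid-mediated alcoholysis, followed by an exchange of the end groups. It sets out from 18 and comes back at 19.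
- Allyl alcohol with quinidine or quinine (1.1 equiv, the appropriate one being chosen by trial) in toluene at −55 °C opens the carbonyl next to the (R)-α-carbon and gives the allyl hemiester F7.
- EtSH with EDC and DMAP (cat.) converts the free acid into the allyl ester thioester F8.
- Pd(PPh3)4 with morpholine removes the allyl group under neutral conditions to give 19.

## Further compounds

F1 | step 13 | (2S,3R,4R)-3-[(tert-butyldimethylsilyl)oxy]-5-(ethylsulfanyl)-2,4-dimethyl-5-oxopentanoic acid (enantiomer of 19) | CCSC(=O)[C@H](C)[C@H](O[Si](C)(C)C(C)(C)C)[C@H](C)C(=O)O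
F2 | step 13 | S-ethyl (2R,3S,4S)-3-[(tert-butyldimethylsilyl)oxy]-5-chloro-2,4-dimethyl-5-oxopentanethioate | CCSC(=O)[C@H](C)[C@H](O[Si](C)(C)C(C)(C)C)[C@H](C)C(=O)Cl
F3 | step 13 | S-ethyl (2R,3R,4S,6S)-3-[(tert-butyldimethylsilyl)oxy]-6-(6-ethyl-3,5-dimethyl-4-oxo-4H-pyran-2-yl)-2,4-dimethyl-5-oxoheptanethioate | CCSC(=O)[C@H](C)[C@H](O[Si](C)(C)C(C)(C)C)[C@H](C)C(=O)[C@@H](C)c1oc(CC)c(C)c(=O)c1C
F4 | step 12 | (4R,6R)-5-hydroxy-4,6-dimethylnonane-3,7-dione | CCC(=O)[C@H](C)C(O)[C@@H](C)C(=O)CC
F5 | step 12 | (4R,6R)-4,6-dimethyl-3,7-dioxononan-5-yl (2R,3S,4S)-3-[(tert-butyldimethylsilyl)oxy]-5-(ethylsulfanyl)-2,4-dimethyl-5-oxopentanoate | CCC(=O)[C@H](C)C(OC(=O)[C@H](C)[C@H](O[Si](C)(C)C(C)(C)C)[C@H](C)C(=O)SCC)[C@@H](C)C(=O)CC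
F6 | step 12 | (4R,6R)-4,6-dimethyl-3,7-dioxononan-5-yl (2R,3R,4S,6S)-3-[(tert-butyldimethylsilyl)oxy]-6-(6-ethyl-3,5-dimethyl-4-oxo-4H-pyran-2-yl)-2,4-dimethyl-5-oxoheptanoate | CCC(=O)[C@H](C)C(OC(=O)[C@H](C)[C@H](O[Si](C)(C)C(C)(C)C)[C@H](C)C(=O)[C@@H](C)c1oc(CC)c(C)c(=O)c1C)[C@@H](C)C(=O)CC
F7 | step 11 | (2S,3R,4R)-3-[(tert-butyldimethylsilyl)oxy]-2,4-dimethyl-5-oxo-5-(prop-2-en-1-yloxy)pentanoic acid | C=CCOC(=O)[C@H](C)[C@H](O[Si](C)(C)C(C)(C)C)[C@H](C)C(=O)O
F8 | step 11 | prop-2-en-1-yl (2R,3S,4S)-3-[(tert-butyldimethylsilyl)oxy]-5-(ethylsulfanyl)-2,4-dimethyl-5-oxopentanoate | C=CCOC(=O)[C@H](C)[C@H](O[Si](C)(C)C(C)(C)C)[C@H](C)C(=O)SCC
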